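**Retrosynthetic overview**
1. The target 22 comes from its 2,3,5-trimethoxyphenyl analogue 20 (oxidative demethylation, then reduction); the E-chloroalkene C9=C11 of 20 comes from aryl ketone 18 through an enol triflate and chloride capture of an α-aryl vinyl cation.
2. Rings A and B are formed together from the open-chain (E)-aryl trienone 13 by a Lewis acid-promoted intramolecular Diels–Alder reaction that makes the ring-fusion bond C5–C10 and the bond C8–C9.
3. Enabling feature: ring B is a cyclohexane whose C9 carries the sp2 carbon C11 next to the quaternary C10 and whose C6–C7 bond can be an alkene. This is a Diels–Alder retron with dienophile C9=C10 (activated by C11=O), diene C5=C6–C7=C8, and the chain C1–C4 (the later ring A) as tether.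
4. A temporary silyloxy stereocentre at C2 (a C–O bond not in the target) fixes the absolute sense of the cycloaddition and is removed afterwards by radical deoxygenation.
5. Trienone 13 comes from alkyne 9 (carboalumination sets the E-alkene and brings the C10 methyl) and aldehyde 4; 9 comes from dienal 7 by asymmetric propargylation.

Key step: step 9

Remark: the decalin is numbered as in drimane (C1–C10, C11 on C9, methyl groups on C4, C4, C8 and C10); α is the face opposite to the C10 methyl group, β the same face.

**Step 1**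
Reactants: 1 2-hydroxy-3-methoxybenzaldehyde (o-vanillin)
Product: 3 2,5-dihydroxy-3-methoxybenzaldehyde, via potassium aryl sulfate 2 (not isolated)
Conditions: K2S2O8, aq. NaOH, 0 °C → rt; then aq. HCl, 80 °C
Reagents that add atoms: potassium peroxodisulfate, [K+].[K+].[O-]S(=O)(=O)OOS(=O)(=O)[O-]
Why: Elbs persulfate oxidation: the phenoxide attacks a peroxide oxygen through its free para carbon, and acid hydrolysis of the aryl sulfate frees the second phenol.

**Step 2**
Reactants: 3 2,5-dihydroxy-3-methoxybenzaldehyde
Product: 4 2,3,5-trimethoxybenzaldehyde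
Conditions: MeI, K2CO3, DMF, rt
Reagents that add atoms: iodomethane, CI
Why: Williamson O-methylation of both phenols; the aldehyde is inert and no stereocentre is involved.

**Step 3**
Reactants: 5 methyl 3,3-dimethylpent-4-enoate
Product: 6 methyl (4E,6E)-3,3-dimethylocta-4,6-dienoate
Conditions: (E)-prop-1-enylboronic acid pinacol ester, Pd(OAc)2 (10 mol %), 1,2-bis(phenylsulfinyl)ethane (10 mol %), 2,6-dimethyl-1,4-benzoquinone, AcOH, dioxane, 45 °C
Reagents that add atoms: (E)-prop-1-enylboronic acid pinacol ester, C/C=C/B1OC(C)(C)C(C)(C)O1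
Why: oxidative Heck vinylation of a terminal olefin with an alkenylboronate: transmetalation, insertion with palladium on the internal carbon and β-hydride elimination (possible only away from the quaternary carbon) should give the E,E-diene with the propenyl geometry retained.

**Step 4**
Reactants: 6 methyl (4E,6E)-3,3-dimethylocta-4,6-dienoate
Product: 7 (4E,6E)-3,3-dimethylocta-4,6-dienal
Conditions: i-Bu2AlH, CH2Cl2, −78 °C; then MeOH, aq. KNaC4H4O6
Reagents that add atoms: none
Why: partial ester reduction; the tetrahedral aluminium hemiacetal survives at −78 °C and gives the aldehyde on work-up.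

**Step 5**
Reactants: 7 (4E,6E)-3,3-dimethylocta-4,6-dienal
Product: 8 (4R,7E,9E)-6,6-dimethylundeca-7,9-dien-1-yn-4-ol
Conditions: allenylboronic acid pinacol ester, (R)-TRIP (5 mol %), 4 Å sieves, toluene, −20 °C
Reagents that add atoms: allenylboronic acid pinacol ester, C=C=CB1OC(C)(C)C(C)(C)O1
Why: phosphoric acid-catalysed asymmetric propargylation of an aldehyde with an allenylboronate (SE2' addition through a six-membered chair transition state organised by the chiral acid), which should set the carbinol centre (the later C2) as R with the (R)-catalyst.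

**Step 6**
Reactants: 8 (4R,7E,9E)-6,6-dimethylundeca-7,9-dien-1-yn-4-ol
Product: 9 triethyl{[(4R,7E,9E)-6,6-dimethylundeca-7,9-dien-1-yn-4-yl]oxy}silane
Conditions: Et3SiCl, imidazole, DMF, 0 °C → rt
Reagents that add atoms: chlorotriethylsilane, CC[Si](Cl)(CC)CC
Why: silylation of the secondary alcohol masks it through the organometallic and Lewis acid steps.

**Step 7**
Reactants: 9 triethyl{[(4R,7E,9E)-6,6-dimethylundeca-7,9-dien-1-yn-4-yl]oxy}silane; 4 2,3,5-trimethoxybenzaldehyde
Product: 12 (2E,5R,8E,10E)-3,7,7-trimethyl-5-(triethylsilyloxy)-1-(2,3,5-trimethoxyphenyl)dodeca-2,8,10-trien-1-ol (both C1 epimers), via alkenylalane 10 (not isolated), via lithium alanate 11 (not isolated)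
Conditions: AlMe3, Cp2ZrCl2 (cat.), CH2Cl2, 0 °C → rt; evaporate; n-BuLi, THF, −78 °C; then 4, −78 → 0 °C
Reagents that add atoms: trimethylaluminium, C[Al](C)C
Why: Negishi carboalumination (syn addition of Me–Al across the terminal alkyne, methyl on the internal carbon) gives the E-alkenylalane, whose butyl ate complex transfers the alkenyl group to the aldehyde with retention of alkene geometry; the new carbinol centre is uncontrolled and is erased in step 8.

**Step 8**
Reactants: 12 (2E,5R,8E,10E)-3,7,7-trimethyl-5-(triethylsilyloxy)-1-(2,3,5-trimethoxyphenyl)dodeca-2,8,10-trien-1-ol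
Product: 13 (2E,5R,8E,10E)-3,7,7-trimethyl-5-(triethylsilyloxy)-1-(2,3,5-trimethoxyphenyl)dodeca-2,8,10-trien-1-one
Conditions: MnO2, CH2Cl2, rt
Reagents that add atoms: none
Why: MnO2 oxidises the allylic and benzylic alcohol to the enone under neutral conditions without touching the alkene geometry or the silyl ether.

**Step 9**
Reactants: 13 (2E,5R,8E,10E)-3,7,7-trimethyl-5-(triethylsilyloxy)-1-(2,3,5-trimethoxyphenyl)dodeca-2,8,10-trien-1-one
Product: 15 (2S,5S,8S,9S,10S)-2-hydroxy-11-(2,3,5-trimethoxyphenyl)drim-6-en-11-one (2α-OH, 5α-H, 8β-Me, 9β-aroyl, 10β-Me), via silyl ether adduct 14 (not isolated)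
Conditions: MeAlCl2 (1.5 equiv), CH2Cl2, −78 → 0 °C; then 1 M HCl, THF, rt
Reagents that add atoms: none
Why: The Lewis acid, bound to the carbonyl and the ortho-methoxy oxygen, lowers the LUMO of the (E)-enone, which adds to the tethered E,E-diene in a concerted, asynchronous [4+2] cycloaddition (type 1 intramolecular Diels–Alder reaction; closest precedent: Lewis acid-promoted cyclisations of (E)-2,7,9-decatrienoyl systems to trans-fused octalins, including β-methyl dienophiles that create an angular methyl group). Ring B closes as a cyclohexene through the two new bonds C5–C10 and C8–C9, and ring A closes at the same time as the six-membered tether ring (C10, C1–C4, C5) through the C5–C10 bond alone. Suprafacial addition turns the E-enone geometry into the cis relation of the C10 methyl and the C9 aroyl group, and the E,E-diene geometry into the cis relation of C4 and the C8 methyl, which fixes C8 relative to C5. The trans ring fusion (C5–H anti to the C10 methyl) follows from the endo transition state, in which the complexed aroyl group lies under the diene and the tether is therefore exo and chair-like. The absolute sense is set by the C2 silyloxy group, which must be equatorial in that chair because the axial position is syn-axial to both the C10 methyl and the axial C4 methyl. The step needs endo over exo selectivity and an unchanged E-enone, which the substrate secures through the ortho-methoxy group (two-point binding of MeAlCl2 allows reaction at low temperature) and the geometrically pure trisubstituted alkene; the acidic work-up removes the silyl group.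

**Step 10**
Reactants: 15 (2S,5S,8S,9S,10S)-2-hydroxy-11-(2,3,5-trimethoxyphenyl)drim-6-en-11-one
Product: 16 (2S,5S,8S,9S,10S)-2-hydroxy-11-(2,3,5-trimethoxyphenyl)driman-11-one
Conditions: H2 (1 atm), 10% Pd/C, EtOAc, rt
Reagents that add atoms: none
Why: heterogeneous hydrogenation saturates the only accessible alkene (cis-disubstituted C6=C7); the hindered aryl ketone and the arene should survive, and no stereocentre is formed.

**Step 11**
Reactants: 16 (2S,5S,8S,9S,10S)-2-hydroxy-11-(2,3,5-trimethoxyphenyl)driman-11-one
Product: 17 O-[(2S,5S,8S,9S,10S)-11-oxo-11-(2,3,5-trimethoxyphenyl)driman-2-yl] 1H-imidazole-1-carbothioate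
Conditions: 1,1'-thiocarbonyldiimidazole, DMAP (cat.), ClCH2CH2Cl, 70 °C
Reagents that add atoms: 1,1'-thiocarbonyldiimidazole, S=C(n1ccnc1)n1ccnc1
Why: acylation of the unhindered equatorial C2 alcohol gives the thiocarbonyl derivative needed for radical deoxygenation.

**Step 12**
Reactants: 17 O-[(2S,5S,8S,9S,10S)-11-oxo-11-(2,3,5-trimethoxyphenyl)driman-2-yl] 1H-imidazole-1-carbothioate
Product: 18 (5S,8S,9S,10S)-11-(2,3,5-trimethoxyphenyl)driman-11-one
Conditions: n-Bu3SnH, AIBN (cat.), toluene, 110 °C
Reagents that add atoms: none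
Why: Barton–McCombie deoxygenation: the stannyl radical adds to C=S, β-scission gives the secondary C2 radical, and hydrogen transfer leaves a methylene group, which removes the temporary stereocentre.

**Step 13**
Reactants: 18 (5S,8S,9S,10S)-11-(2,3,5-trimethoxyphenyl)driman-11-one
Product: 20 (5S,8S,10S,9(11)E)-11-chloro-11-(2,3,5-trimethoxyphenyl)drim-9(11)-ene, via enol triflate 19 (not isolated)
Conditions: Tf2O, 2,6-di-tert-butyl-4-methylpyridine, CH2Cl2, 0 °C → rt; then n-Bu4NCl, (CF3)2CHOH, 40 °C
Reagents that add atoms: tetrabutylammonium chloride, CCCC[N+](CCCC)(CCCC)CCCC.[Cl-]; trifluoromethanesulfonic anhydride, O=S(=O)(OS(=O)(=O)C(F)(F)F)C(F)(F)F (its CF3SO2 group is carried only by 19)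
Why: Tf2O sulfonylates the ketone oxygen and the hindered base removes the only α-hydrogen (C9–H) to give the enol triflate, which ionises in the fluorinated alcohol to the linear α-aryl vinyl cation (vinylic SN1 substitution, stabilised by the ortho-methoxyaryl group); chloride should add in the C8–C9–C10 plane from the side of C8, where only an equatorial hydrogen stands, and not from the side of C10, where the equatorial C1 methylene blocks the path, so that both triflate isomers converge on the E-chloroalkene.

**Step 14**
Reactants: 20 (5S,8S,10S,9(11)E)-11-chloro-11-(2,3,5-trimethoxyphenyl)drim-9(11)-ene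
Product: 22 2-[(E)-chloro[(2S,4aS,8aS)-2,5,5,8a-tetramethyloctahydronaphthalen-1(2H)-ylidene]methyl]-6-methoxybenzene-1,4-diol (target), via quinone 21 (not isolated)
Conditions: (NH4)2Ce(NO3)6, MeCN/H2O, 0 °C; then aq. Na2S2O4, EtOAc, rt
Reagents that add atoms: water, O
Why: oxidative demethylation of the para-dimethoxy pair (arene radical cation, water attack at the two methoxy-bearing carbons, loss of methanol) gives the methoxy-para-quinone, which dithionite reduces to the hydroquinone; the third methoxy group and the chloroalkene should not be touched.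

**Compound list**
1 | 2-hydroxy-3-methoxybenzaldehyde (o-vanillin) | COc1cccc(C=O)c1O | starting material
2 | potassium 3-formyl-4-hydroxy-5-methoxyphenyl sulfate (formed in the flask) | COc1cc(OS(=O)(=O)[O-])cc(C=O)c1O.[K+] | intermediate
3 | 2,5-dihydroxy-3-methoxybenzaldehyde | COc1cc(O)cc(C=O)c1O | intermediate
4 | 2,3,5-trimethoxybenzaldehyde | COc1cc(OC)cc(C=O)c1OC | intermediate
5 | methyl 3,3-dimethylpent-4-enoate | COC(=O)CC(C)(C)C=C | starting material
6 | methyl (4E,6E)-3,3-dimethylocta-4,6-dienoate | COC(=O)CC(C)(C)/C=C/C=C/C | intermediate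
7 | (4E,6E)-3,3-dimethylocta-4,6-dienal | O=CCC(C)(C)/C=C/C=C/C | intermediate
8 | (4R,7E,9E)-6,6-dimethylundeca-7,9-dien-1-yn-4-ol | C#CC[C@@H](O)CC(C)(C)/C=C/C=C/C | intermediate
9 | triethyl{[(4R,7E,9E)-6,6-dimethylundeca-7,9-dien-1-yn-4-yl]oxy}silane | C#CC[C@@H](O[Si](CC)(CC)CC)CC(C)(C)/C=C/C=C/C | intermediate
10 | dimethyl[(1E,4S,7E,9E)-2,6,6-trimethyl-4-(triethylsilyloxy)undeca-1,7,9-trien-1-yl]alane (formed in the flask; same spatial arrangement at the silyloxy carbon as 9) | C[Al](C)/C=C(\C)C[C@@H](O[Si](CC)(CC)CC)CC(C)(C)/C=C/C=C/C | intermediate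
11 | lithium butyl(dimethyl)[(1E,4S,7E,9E)-2,6,6-trimethyl-4-(triethylsilyloxy)undeca-1,7,9-trien-1-yl]aluminate (formed in the flask) | [Li+].CCCC[Al-](C)(C)/C=C(\C)C[C@@H](O[Si](CC)(CC)CC)CC(C)(C)/C=C/C=C/C | intermediate
12 | (2E,5R,8E,10E)-3,7,7-trimethyl-5-(triethylsilyloxy)-1-(2,3,5-trimethoxyphenyl)dodeca-2,8,10-trien-1-ol, both C1 epimers | COc1cc(OC)cc(C(O)/C=C(\C)C[C@@H](O[Si](CC)(CC)CC)CC(C)(C)/C=C/C=C/C)c1OC | intermediate
13 | (2E,5R,8E,10E)-3,7,7-trimethyl-5-(triethylsilyloxy)-1-(2,3,5-trimethoxyphenyl)dodeca-2,8,10-trien-1-one | COc1cc(OC)cc(C(=O)/C=C(\C)C[C@@H](O[Si](CC)(CC)CC)CC(C)(C)/C=C/C=C/C)c1OC | intermediate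
14 | (2S,5S,8S,9S,10S)-2-(triethylsilyloxy)-11-(2,3,5-trimethoxyphenyl)drim-6-en-11-one (formed in the flask) | COc1cc(OC)cc(C(=O)[C@H]2[C@@H](C)C=C[C@H]3C(C)(C)C[C@H](O[Si](CC)(CC)CC)C[C@]23C)c1OC | intermediate
15 | (2S,5S,8S,9S,10S)-2-hydroxy-11-(2,3,5-trimethoxyphenyl)drim-6-en-11-one | COc1cc(OC)cc(C(=O)[C@H]2[C@@H](C)C=C[C@H]3C(C)(C)C[C@H](O)C[C@]23C)c1OC | intermediate
16 | (2S,5S,8S,9S,10S)-2-hydroxy-11-(2,3,5-trimethoxyphenyl)driman-11-one | COc1cc(OC)cc(C(=O)[C@H]2[C@@H](C)CC[C@H]3C(C)(C)C[C@H](O)C[C@]23C)c1OC | intermediate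
17 | O-[(2S,5S,8S,9S,10S)-11-oxo-11-(2,3,5-trimethoxyphenyl)driman-2-yl] 1H-imidazole-1-carbothioate | COc1cc(OC)cc(C(=O)[C@H]2[C@@H](C)CC[C@H]3C(C)(C)C[C@H](OC(=S)n4ccnc4)C[C@]23C)c1OC | intermediate
18 | (5S,8S,9S,10S)-11-(2,3,5-trimethoxyphenyl)driman-11-one | COc1cc(OC)cc(C(=O)[C@H]2[C@@H](C)CC[C@H]3C(C)(C)CCC[C@]23C)c1OC | intermediate
19 | (5S,8S,10S)-11-(2,3,5-trimethoxyphenyl)drim-9(11)-en-11-yl trifluoromethanesulfonate, E/Z mixture (formed in the flask) | COc1cc(OC)cc(C(OS(=O)(=O)C(F)(F)F)=C2[C@@H](C)CC[C@H]3C(C)(C)CCC[C@]23C)c1OC | intermediate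
20 | (5S,8S,10S,9(11)E)-11-chloro-11-(2,3,5-trimethoxyphenyl)drim-9(11)-ene | COc1cc(OC)cc(/C(Cl)=C2/[C@@H](C)CC[C@H]3C(C)(C)CCC[C@]23C)c1OC | intermediate
21 | 2-[(5S,8S,10S,9(11)E)-11-chlorodrim-9(11)-en-11-yl]-6-methoxy-1,4-benzoquinone (formed in the flask) | COC1=CC(=O)C=C(/C(Cl)=C2/[C@@H](C)CC[C@H]3C(C)(C)CCC[C@]23C)C1=O | intermediate
22 | 2-[(E)-chloro[(2S,4aS,8aS)-2,5,5,8a-tetramethyloctahydronaphthalen-1(2H)-ylidene]methyl]-6-methoxybenzene-1,4-diol | COc1cc(O)cc(/C(Cl)=C2/[C@@H](C)CC[C@H]3C(C)(C)CCC[C@]23C)c1O | target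

**Step count**
Total: 14 steps. Longest linear sequence: 12 steps (5 → 22, steps 3–14); aldehyde 4 is made in 2 steps and joins in step 7.

**Steps most likely to fail, with fallbacks**

Step 9. The cycloaddition of the β,β-disubstituted enone onto the neopentyl-flanked diene may be slow. The Lewis acid may then isomerise the enone, erode the endo (trans-fusion) preference, or eliminate the silyloxy group vinylogously before the rings close. The fallback changes the activation from a neutral Lewis acid complex to a cationic dienophile (ionic Diels–Alder reaction). Setting out from 13, treatment with 1,2-bis(trimethylsilyloxy)ethane and catalytic Me3SiOTf in CH2Cl2 at −78 °C should form the 2-alkenyl-1,3-dioxolan-2-ylium ion, which cyclises at low temperature to the ketal cycloadduct (2S,5S,8S,9S,10S)-11,11-(ethylenedioxy)-2-(triethylsilyloxy)-11-(2,3,5-trimethoxyphenyl)drim-6-ene F1. Aqueous HCl in THF then removes the dioxolane and the silyl group and the route is rejoined at 15.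

Step 13. Sulfonylation and deprotonation at the congested C9–H may stall, the vinyl cation may be captured by solvent, or chloride may add from both sides. The fallback replaces the cationic substitution by a stereoretentive metal-catalysed exchange. Setting out from 18, deprotonation with KN(SiMe3)2 and trapping with PhNTf2 gives 19 as an isolated compound, so no compound outside the list is made (F0). Its geometrical isomers are separated, and the isomer with the triflate on the C8 side is converted with Ni(cod)2 (zerovalent nickel, catalytic) and LiCl in DMA/THF into 20, where the route is rejoined; the other isomer is hydrolysed back to 18.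

Step 5. The allenylboronate addition to this hindered aliphatic aldehyde may proceed with insufficient enantioselectivity, which would carry through to the final product. The fallback sets the centre by resolution of an epoxide instead. Setting out from 7, dimethylsulfonium methylide (Me3SI, n-BuLi, THF) gives racemic 2-[(3E,5E)-2,2-dimethylhepta-3,5-dien-1-yl]oxirane F2. Hydrolytic kinetic resolution with the enantiomer of (salen)Co(OAc) (trivalent cobalt) that consumes the R epoxide (0.55 equiv H2O) leaves (S)-2-[(3E,5E)-2,2-dimethylhepta-3,5-dien-1-yl]oxirane F3. Opening of F3 at the terminal carbon with LiC≡CH·H2NCH2CH2NH2 in DMSO gives 8, where the route is rejoined.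

**Further compounds**
F1 | step 9 | (2S,5S,8S,9S,10S)-11,11-(ethylenedioxy)-2-(triethylsilyloxy)-11-(2,3,5-trimethoxyphenyl)drim-6-ene | COc1cc(OC)cc(C2([C@H]3[C@@H](C)C=C[C@H]4C(C)(C)C[C@H](O[Si](CC)(CC)CC)C[C@]34C)OCCO2)c1OC
F0 | step 13 | none | none
F2 | step 5 | racemic 2-[(3E,5E)-2,2-dimethylhepta-3,5-dien-1-yl]oxirane | C1OC1CC(C)(C)/C=C/C=C/C
F3 | step 5 | (S)-2-[(3E,5E)-2,2-dimethylhepta-3,5-dien-1-yl]oxirane | C1O[C@H]1CC(C)(C)/C=C/C=C/C
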